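**Plan**
- Retrosynthesis: ring C is opened at O1–C2 (cyclodehydration of an o-hydroxyaryl 1,3-diketone). The chain is then cut at C3–C4 (crossed Claisen) into a pentamethoxybenzoyl donor (ring A plus C4) and O-benzylacetosyringone (ring B plus C2 and C3). C4–C4a goes back to carboxylation of pentamethoxybenzene.
- Enabling feature: every carbon of ring A bears oxygen. With O1 and the C5 oxygen both as methyl ethers, the acyl partner is a C6(OMe)5 group symmetric about the C4a–C7 axis. Its two ortho methoxyls are equivalent: whichever is unmasked becomes O1, and the other ends as the 5-OH.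
- Forward: ring A is oxygenated and carboxylated (Thiele–Winter reaction of 2,6-dimethoxybenzoquinone, methylation, lithiation–CO2) and acetosyringone is benzylated. The chain is joined at C3–C4, and ring C closes last, after BCl3 unmasks one ortho oxygen; the same acid treatment frees the 5-OH.
- Stereochemistry: the target is achiral and has no stereogenic double bond, so nothing has to be controlled.

Key step: step 6

Remark: lithium, sodium and boron salts of a product that are only protonated or hydrolysed during aqueous work-up are counted as the product itself and get no number.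

**Route**

Step 1
Reactants: 1 2,6-dimethoxy-1,4-benzoquinone
Product: 2 3,5-dimethoxybenzene-1,2,4-triyl triacetate
Conditions: Ac2O, cat. H2SO4, rt
Reagents that add atoms: acetic anhydride, CC(=O)OC(C)=O
Why: Thiele–Winter acetoxylation, in which acid-catalysed conjugate addition of acetate to the only free quinone position (C3 and C5 are equivalent) and peracetylation of the resulting hydroquinone should place all five oxygens of ring A on the benzene ring.

Step 2
Reactants: 2 3,5-dimethoxybenzene-1,2,4-triyl triacetate
Product: 4 pentamethoxybenzene, via dimethoxybenzenetriol 3 (not isolated)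
Conditions: Me2SO4, aq. NaOH, MeOH, Na2S2O4, N2, 0 to 40 °C
Reagents that add atoms: dimethyl sulfate, COS(=O)(=O)OC
Why: One-pot saponification and Williamson O-methylation, run under nitrogen with dithionite so that the air-sensitive triol is methylated as soon as it is released.

Step 3
Reactants: 4 pentamethoxybenzene
Product: 6 pentamethoxybenzoic acid, via pentamethoxyphenyllithium 5 (not isolated)
Conditions: n-BuLi, TMEDA, THF, 0 °C; then CO2, −78 °C to rt; aq. HCl
Reagents that add atoms: carbon dioxide, O=C=O
Why: Directed ortho-metalation, since the single ring C–H is flanked by two methoxyls and should be lithiated cleanly, and carboxylation of the aryllithium forms the future C4–C4a bond.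

Step 4
Reactants: 6 pentamethoxybenzoic acid
Product: 7 pentamethoxybenzoyl chloride
Conditions: (COCl)2, cat. DMF, CH2Cl2, 0 °C to rt; used crude
Reagents that add atoms: oxalyl chloride, ClC(=O)C(=O)Cl
Why: Acid chloride formation through the Vilsmeier-type chloroiminium species, which is safe here because the ring has no free position for electrophilic attack and di-ortho-alkoxybenzoyl chlorides are stable, isolable compounds.

Step 5
Reactants: 8 acetosyringone; 9 benzyl bromide
Product: 10 1-(4-benzyloxy-3,5-dimethoxyphenyl)ethanone
Conditions: BnBr, K2CO3, DMF, 60 °C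
Reagents that add atoms: benzyl bromide 9, BrCc1ccccc1
Why: Williamson ether synthesis on the acidic para-acyl phenol, which removes the only proton that would compete with enolate formation in the next step.

Step 6
Reactants: 10 1-(4-benzyloxy-3,5-dimethoxyphenyl)ethanone; 7 pentamethoxybenzoyl chloride
Product: 12 1-(4-benzyloxy-3,5-dimethoxyphenyl)-3-(pentamethoxyphenyl)propane-1,3-dione, via lithium enolate 11 (not isolated)
Conditions: LiN(SiMe3)2 (2.2 equiv), THF, −78 °C; then 7, −78 °C to rt; aq. NH4Cl
Reagents that add atoms: none
Why: LiN(SiMe3)2 should convert methyl ketone 10 completely into lithium enolate 11, whose α-carbon adds to the carbonyl of acid chloride 7; loss of chloride from the tetrahedral intermediate forms the C3–C4 bond, and the second equivalent of base at once turns the diketone into its chelated lithium diketonate. The closest known reaction type is the crossed Claisen C-acylation of aryl methyl ketone lithium enolates with aroyl chlorides used to prepare flavone diketones. No ring closes and no stereocentre is formed. The step needs C- over O-acylation and mono- over diacylation: the O–Li-bound enolate in THF at low temperature should react at carbon, any enol ester formed is itself an acyl donor towards remaining enolate, and the diketonate is the thermodynamic sink and is inert to a second acylation. The substrates secure the rest: 7 has no α-hydrogen and cannot enolise or form a ketene, 10 has one enolisable position, and the symmetric pentamethoxyphenyl group leaves no regiochemical question for ring A.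

Step 7
Reactants: 12 1-(4-benzyloxy-3,5-dimethoxyphenyl)-3-(pentamethoxyphenyl)propane-1,3-dione
Product: 13 1-(2-hydroxy-3,4,5,6-tetramethoxyphenyl)-3-(4-hydroxy-3,5-dimethoxyphenyl)propane-1,3-dione
Conditions: BCl3 (4 equiv), C6HMe5, CH2Cl2, −78 to 0 °C; then MeOH, aq. HCl
Reagents that add atoms: none
Why: Chelation-directed ortho-demethylation of an aryl ketone, in which boron held on the ketone oxygen activates the neighbouring methoxyl for attack by chloride (the two ortho methoxyls are equivalent, and the aryloxyboron chelate formed after the first cleavage shields the second), while the benzyl ether, the most labile ether present, is cleaved in the same pot with pentamethylbenzene trapping the benzyl cation.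

Step 8
Reactants: 13 1-(2-hydroxy-3,4,5,6-tetramethoxyphenyl)-3-(4-hydroxy-3,5-dimethoxyphenyl)propane-1,3-dione
Product: 15 5,4'-dihydroxy-6,7,8,3',5'-pentamethoxyflavone, via hexamethoxyflavone 14 (not isolated)
Conditions: conc. HCl, EtOH, reflux
Reagents that add atoms: none
Why: Acid-catalysed cyclodehydration of the o-hydroxyaryl 1,3-diketone closes ring C through O1–C2, and continued heating should cleave only the 5-methoxyl peri to the protonated C4 carbonyl (acid-promoted selective 5-O-demethylation of polymethoxyflavones), the product being stabilised by the C4=O···HO–C5 hydrogen bond.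

**Compound list**

1 | 2,6-dimethoxy-1,4-benzoquinone | COC1=CC(=O)C=C(OC)C1=O | starting material
2 | 3,5-dimethoxybenzene-1,2,4-triyl triacetate | COc1cc(OC(C)=O)c(OC(C)=O)c(OC)c1OC(C)=O | intermediate
3 | 3,5-dimethoxybenzene-1,2,4-triol | COc1cc(O)c(O)c(OC)c1O | intermediate (not isolated)
4 | pentamethoxybenzene | COc1cc(OC)c(OC)c(OC)c1OC | intermediate
5 | pentamethoxyphenyllithium | [Li]c1c(OC)c(OC)c(OC)c(OC)c1OC | intermediate (not isolated)
6 | pentamethoxybenzoic acid | COc1c(OC)c(OC)c(C(=O)O)c(OC)c1OC | intermediate
7 | pentamethoxybenzoyl chloride | COc1c(OC)c(OC)c(C(=O)Cl)c(OC)c1OC | intermediate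
8 | acetosyringone, 1-(4-hydroxy-3,5-dimethoxyphenyl)ethanone | CC(=O)c1cc(OC)c(O)c(OC)c1 | starting material
9 | benzyl bromide | BrCc1ccccc1 | starting material
10 | 1-(4-benzyloxy-3,5-dimethoxyphenyl)ethanone | CC(=O)c1cc(OC)c(OCc2ccccc2)c(OC)c1 | intermediate
11 | lithium 1-(4-benzyloxy-3,5-dimethoxyphenyl)ethenolate | [Li]OC(=C)c1cc(OC)c(OCc2ccccc2)c(OC)c1 | intermediate (not isolated)
12 | 1-(4-benzyloxy-3,5-dimethoxyphenyl)-3-(pentamethoxyphenyl)propane-1,3-dione | COc1c(OC)c(OC)c(C(=O)CC(=O)c2cc(OC)c(OCc3ccccc3)c(OC)c2)c(OC)c1OC | intermediate
13 | 1-(2-hydroxy-3,4,5,6-tetramethoxyphenyl)-3-(4-hydroxy-3,5-dimethoxyphenyl)propane-1,3-dione | COc1cc(C(=O)CC(=O)c2c(O)c(OC)c(OC)c(OC)c2OC)cc(OC)c1O | intermediate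
14 | 2-(4-hydroxy-3,5-dimethoxyphenyl)-5,6,7,8-tetramethoxy-4H-chromen-4-one (4'-hydroxy-5,6,7,8,3',5'-hexamethoxyflavone) | COc1cc(-c2cc(=O)c3c(OC)c(OC)c(OC)c(OC)c3o2)cc(OC)c1O | intermediate (not isolated)
15 | 5,4'-dihydroxy-6,7,8,3',5'-pentamethoxyflavone, 5-hydroxy-2-(4-hydroxy-3,5-dimethoxyphenyl)-6,7,8-trimethoxy-4H-chromen-4-one | COc1cc(-c2cc(=O)c3c(O)c(OC)c(OC)c(OC)c3o2)cc(OC)c1O | target

**Count and risks**

Total step count: 8. Longest linear sequence: 7 steps (steps 1, 2, 3, 4, 6, 7 and 8, from quinone 1); the ring B branch adds step 5.

Steps most likely to fail: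

1. Step 7. Ether cleavage may lose its site selectivity: once boron is locked in the diketonate chelate it may not be delivered to the ortho methoxyl, so the cleavage could stall or spread to the other crowded methyl ethers of ring A. The fallback moves the directed demethylation to acid 6, where a single carbonyl directs it, and carries the freed phenol through the Claisen step as a benzyl ether. It sets out from 6 and comes back at 13.
   - Acid 6 with BCl3 in CH2Cl2 should give 2-hydroxy-3,4,5,6-tetramethoxybenzoic acid F1.
   - BnBr and K2CO3 in DMF convert it into benzyl 2-(benzyloxy)-3,4,5,6-tetramethoxybenzoate F2.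
   - KOH in aqueous DMSO with heating (hindered ester) gives 2-(benzyloxy)-3,4,5,6-tetramethoxybenzoic acid F3.
   - (COCl)2 with cat. DMF gives 2-(benzyloxy)-3,4,5,6-tetramethoxybenzoyl chloride F4.
   - Acylation of enolate 11 under the conditions of step 6 gives 1-(2-benzyloxy-3,4,5,6-tetramethoxyphenyl)-3-(4-benzyloxy-3,5-dimethoxyphenyl)propane-1,3-dione F5.
   - Hydrogenolysis (H2, palladium on carbon, EtOAc) removes both benzyl groups and rejoins the route at 13.

2. Step 6. The enolate may be acylated at oxygen to an enol ester, or attack on the hindered, twisted acyl chloride may be slow enough that the amide base consumes it. The fallback is a thermodynamic ester Claisen condensation; it sets out from 6 and 10 and comes back at 12. Acid 6 is methylated (MeI, K2CO3, DMF) to methyl pentamethoxybenzoate F6. F6 and ketone 10 are then heated with NaH in THF; under these reversible conditions only the C-acylated sodium diketonate can accumulate, and acid work-up gives 12.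

3. Step 8. In the one-pot operation ring closure is fast but proton-driven cleavage of the 5-methyl ether is slow. The reaction may stop at 14, or prolonged heating may begin to cleave other methyl ethers. The fallback separates the two events and replaces the Brønsted-acid cleavage by a chelation-directed Lewis-acid cleavage; it sets out from 13 and comes back at 15. Diketone 13 is cyclised with AcOH and cat. H2SO4 at 100 °C and 14 is isolated. AlCl3 in MeCN, with aluminium chelated between the C4 carbonyl and the C5 oxygen, then removes only the 5-methyl group to give 15. No new compound arises.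

**Further compounds**

F1 | step 7 | 2-hydroxy-3,4,5,6-tetramethoxybenzoic acid | COc1c(OC)c(OC)c(C(=O)O)c(O)c1OC
F2 | step 7 | benzyl 2-(benzyloxy)-3,4,5,6-tetramethoxybenzoate | COc1c(OC)c(OC)c(C(=O)OCc2ccccc2)c(OCc2ccccc2)c1OC
F3 | step 7 | 2-(benzyloxy)-3,4,5,6-tetramethoxybenzoic acid | COc1c(OC)c(OC)c(C(=O)O)c(OCc2ccccc2)c1OC
F4 | step 7 | 2-(benzyloxy)-3,4,5,6-tetramethoxybenzoyl chloride | COc1c(OC)c(OC)c(C(=O)Cl)c(OCc2ccccc2)c1OC
F5 | step 7 | 1-(2-benzyloxy-3,4,5,6-tetramethoxyphenyl)-3-(4-benzyloxy-3,5-dimethoxyphenyl)propane-1,3-dione | COc1c(OC)c(OC)c(C(=O)CC(=O)c2cc(OC)c(OCc3ccccc3)c(OC)c2)c(OCc2ccccc2)c1OC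
F6 | step 6 | methyl pentamethoxybenzoate | COC(=O)c1c(OC)c(OC)c(OC)c(OC)c1OC
F0 | step 8 | none | none
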